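**Plan**

Unit 1 is the flavone whose ring B carries the ether oxygen at its para carbon; unit 2 is the flavone bound to that oxygen through C8 and bearing the 4-hydroxyphenyl group.
Retrosynthesis: after removal of a pivalate on the phenol of unit 2, both C5–O bonds are cut back to C5–H, giving a 5-deoxy biflavone. This is cut at O1–C2 and Cα–Cβ of unit 1 (chalcone, then aldehyde plus paeonol), at the diaryl ether O–C(aryl) bond (8-hydroxyflavone plus 4-fluorobenzaldehyde), and at O1–C2 and Cα–Cβ of unit 2 (2,3-dihydroxy-4-methoxyacetophenone plus 4-(benzyloxy)benzaldehyde).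
Forward: ring C of unit 2 closes first, the C8 phenol is arylated, ring C of unit 1 closes second, benzyl is exchanged for pivalate, both C5 hydroxyls are installed in one operation, and the pivalate is removed.
Enabling feature: in each unit the C4 carbonyl oxygen and the C5–H bond of ring A sit in the O=C4–C4a–C5–H arrangement of an aryl ketone, so the oxygen can carry ruthenium to C5 through a five-membered metallacycle. Because C5 is still unoxygenated when ring C of unit 2 forms, only one hydroxyl of the acetophenone can cyclise and the aryloxy group must sit at C8.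
Stereochemistry: the target has no stereocentre; the chalcone double bonds and the racemic flavanone intermediates are consumed in the oxidative ring closures.

Key step: step 8

Remark: the two flavones are built one after the other, not through a compound carrying both an acetyl group and an aryl aldehyde, which would self-condense under Claisen–Schmidt conditions. 4-(Benzyloxy)benzaldehyde is taken as the commercial protected form of 4-hydroxybenzaldehyde.

**Route**

Step 1
Reactants: 1 2,3-dihydroxy-4-methoxyacetophenone; 2 4-(benzyloxy)benzaldehyde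
Product: 3 (E)-3-[4-(benzyloxy)phenyl]-1-(2,3-dihydroxy-4-methoxyphenyl)prop-2-en-1-one
Conditions: KOH (50% aq., 10 equiv), EtOH, argon, rt, 48 h; then 2 M HCl, 0 °C
Reagents that add atoms: none
Why: Claisen–Schmidt condensation, in which the phenoxide-enolate of 1 adds to the non-enolisable aldehyde 2 and E1cB loss of water gives the E-enone; the benzyl ether is inert to hydroxide and exclusion of air protects the catecholate.

Step 2
Reactants: 3 (E)-3-[4-(benzyloxy)phenyl]-1-(2,3-dihydroxy-4-methoxyphenyl)prop-2-en-1-one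
Product: 5 2-[4-(benzyloxy)phenyl]-8-hydroxy-7-methoxy-4H-chromen-4-one, via racemic flavanone 4 (not isolated)
Conditions: I2 (10 mol %), DMSO, 130 °C
Reagents that add atoms: none
Why: Iodine/DMSO oxidative cyclisation of a 2'-hydroxychalcone, in which only the hydroxyl ortho to the carbonyl can reach the enone β-carbon in a six-membered oxa-Michael closure, flavanone 4 is iodinated at C3 and loses HI, and DMSO reoxidises HI to I2; the second hydroxyl therefore ends at C8.

Step 3
Reactants: 5 2-[4-(benzyloxy)phenyl]-8-hydroxy-7-methoxy-4H-chromen-4-one; 6 4-fluorobenzaldehyde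
Product: 7 4-({2-[4-(benzyloxy)phenyl]-7-methoxy-4-oxo-4H-chromen-8-yl}oxy)benzaldehyde
Conditions: K2CO3 (2 equiv), 6 (1.5 equiv), DMF, N2, 110 °C
Reagents that add atoms: none
Why: Nucleophilic aromatic substitution by addition–elimination, in which the C8 phenoxide attacks the fluorine-bearing carbon activated by the para formyl group, as is usual for phenoxides flanked by two oxygen substituents; the flavone and the benzyl ether are inert to K2CO3 in DMF.

Step 4
Reactants: 7 4-({2-[4-(benzyloxy)phenyl]-7-methoxy-4-oxo-4H-chromen-8-yl}oxy)benzaldehyde; 8 paeonol (2-hydroxy-4-methoxyacetophenone)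
Product: 9 2-[4-(benzyloxy)phenyl]-8-{4-[(E)-3-(2-hydroxy-4-methoxyphenyl)-3-oxoprop-1-en-1-yl]phenoxy}-7-methoxy-4H-chromen-4-one
Conditions: KOH (50% aq., 8 equiv), 8 (1.3 equiv), EtOH/THF, rt, 24–36 h; then 1 M HCl, 0 °C
Reagents that add atoms: none
Why: Claisen–Schmidt condensation in which 7 has no enolisable position, so the enolate of paeonol is the only nucleophile and the formyl group of 7 the only reactive electrophile, giving the E-chalcone; at room temperature any hydroxide-opened pyranone of unit 2 recloses on acidification.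

Step 5
Reactants: 9 2-[4-(benzyloxy)phenyl]-8-{4-[(E)-3-(2-hydroxy-4-methoxyphenyl)-3-oxoprop-1-en-1-yl]phenoxy}-7-methoxy-4H-chromen-4-one
Product: 11 2-[4-(benzyloxy)phenyl]-7-methoxy-8-[4-(7-methoxy-4-oxo-4H-chromen-2-yl)phenoxy]-4H-chromen-4-one, via racemic flavanone 10 (not isolated)
Conditions: I2 (10 mol %), DMSO, 130 °C
Reagents that add atoms: none
Why: Second iodine/DMSO oxidative cyclisation of a 2'-hydroxychalcone (oxa-Michael closure to flavanone 10, then iodination and loss of HI) closes ring C of unit 1; the existing flavone, the diaryl ether and the benzyl ether tolerate these conditions.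

Step 6
Reactants: 11 2-[4-(benzyloxy)phenyl]-7-methoxy-8-[4-(7-methoxy-4-oxo-4H-chromen-2-yl)phenoxy]-4H-chromen-4-one
Product: 12 2-(4-hydroxyphenyl)-7-methoxy-8-[4-(7-methoxy-4-oxo-4H-chromen-2-yl)phenoxy]-4H-chromen-4-one
Conditions: H2 (1 atm), Pd/C (10 wt %), THF/MeOH, rt, stopped after one equivalent of H2
Reagents that add atoms: none
Why: Hydrogenolysis of the benzylic C–O bond on Pd/C, which at 1 atm and room temperature should be faster than reduction of the vinylogous-ester C2=C3 bonds of the two flavones.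

Step 7
Reactants: 12 2-(4-hydroxyphenyl)-7-methoxy-8-[4-(7-methoxy-4-oxo-4H-chromen-2-yl)phenoxy]-4H-chromen-4-one
Product: 13 4-{7-methoxy-8-[4-(7-methoxy-4-oxo-4H-chromen-2-yl)phenoxy]-4-oxo-4H-chromen-2-yl}phenyl pivalate
Conditions: PivCl (1.5 equiv), Et3N (2 equiv), DMAP (10 mol %), CH2Cl2, 0 °C to rt
Reagents that add atoms: pivaloyl chloride, CC(C)(C)C(=O)Cl
Why: DMAP-catalysed acylation of the only free phenol; the pivalate makes this ring electron-poor for the coming oxidation and is stable in CF3CO2H.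

Step 8
Reactants: 13 4-{7-methoxy-8-[4-(7-methoxy-4-oxo-4H-chromen-2-yl)phenoxy]-4-oxo-4H-chromen-2-yl}phenyl pivalate
Product: 15 4-{5-hydroxy-8-[4-(5-hydroxy-7-methoxy-4-oxo-4H-chromen-2-yl)phenoxy]-7-methoxy-4-oxo-4H-chromen-2-yl}phenyl pivalate, via bis(trifluoroacetate) 14 (not isolated)
Conditions: [RuCl2(p-cymene)]2 (10 mol %), PhI(O2CCF3)2 (4 equiv), CF3CO2H/(CF3CO)2O (3:1), 80 °C; then H2O/THF, rt
Reagents that add atoms: [bis(trifluoroacetoxy)iodo]benzene, O=C(OI(OC(=O)C(F)(F)F)c1ccccc1)C(F)(F)F; trifluoroacetic acid, OC(=O)C(F)(F)F (the carboxylate pool from which each new C5 oxygen is drawn)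
Why: In CF3CO2H the chloride ligands of [RuCl2(p-cymene)]2 are exchanged for trifluoroacetate, the C4 carbonyl oxygen of each chromone binds the resulting divalent ruthenium, and carboxylate-assisted metalation–deprotonation cleaves the peri C5–H bond to a five-membered ruthenacycle (Ru–O=C4–C4a–C5). Oxidation by PhI(O2CCF3)2 to a tetravalent ruthenium trifluoroacetate and C–O reductive elimination deliver the C5 trifluoroacetate and return divalent ruthenium, so both units end as bis(trifluoroacetate) 14, which water cleaves at the acyl carbon to diphenol 15. The closest known reaction is the ruthenium-catalysed, ketone-directed ortho C–H hydroxylation of aryl ketones with this oxidant, which has been applied to C5 of simple flavones and chromones; here it runs twice in one molecule. The step forms no ring and no stereocentre. It needs oxygenation at C5 of each unit only: from the C4 oxygen, C5–H is the one C–H bond that gives a five-membered metallacycle (C3–H would need a four-membered one, and C6–H, C8–H and the ring B hydrogens are out of reach), and the ether and methoxy oxygens do not direct. Over-oxidation is held back because each new oxygen stays acylated in the (CF3CO)2O medium and is afterwards chelated to C4=O, and because the phenol of unit 2 is an electron-poor pivalate.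

Step 9
Reactants: 15 4-{5-hydroxy-8-[4-(5-hydroxy-7-methoxy-4-oxo-4H-chromen-2-yl)phenoxy]-7-methoxy-4-oxo-4H-chromen-2-yl}phenyl pivalate
Product: 16 5-hydroxy-8-[4-(5-hydroxy-7-methoxy-4-oxo-4H-chromen-2-yl)phenoxy]-2-(4-hydroxyphenyl)-7-methoxy-4H-chromen-4-one (CNP0415865.0)
Conditions: K2CO3 (3 equiv), MeOH/THF, rt to 40 °C; then 1 M HCl to pH 4–5
Reagents that add atoms: none
Why: Base-mediated transesterification (methanolysis) of the aryl pivalate; the methyl ethers, the diaryl ether and the chromones are inert, and the C5 phenols are only deprotonated and return on acidification.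

**Compound list**

1 | 2,3-dihydroxy-4-methoxyacetophenone | CC(=O)c1ccc(OC)c(O)c1O | starting material
2 | 4-(benzyloxy)benzaldehyde | O=Cc1ccc(OCc2ccccc2)cc1 | starting material
3 | (E)-3-[4-(benzyloxy)phenyl]-1-(2,3-dihydroxy-4-methoxyphenyl)prop-2-en-1-one | COc1ccc(C(=O)/C=C/c2ccc(OCc3ccccc3)cc2)c(O)c1O | intermediate
4 | racemic 2-[4-(benzyloxy)phenyl]-8-hydroxy-7-methoxychroman-4-one (not isolated) | COc1ccc2c(c1O)OC(c1ccc(OCc3ccccc3)cc1)CC2=O | intermediate
5 | 2-[4-(benzyloxy)phenyl]-8-hydroxy-7-methoxy-4H-chromen-4-one | COc1ccc2c(=O)cc(-c3ccc(OCc4ccccc4)cc3)oc2c1O | intermediate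
6 | 4-fluorobenzaldehyde | O=Cc1ccc(F)cc1 | starting material
7 | 4-({2-[4-(benzyloxy)phenyl]-7-methoxy-4-oxo-4H-chromen-8-yl}oxy)benzaldehyde | COc1ccc2c(=O)cc(-c3ccc(OCc4ccccc4)cc3)oc2c1Oc1ccc(C=O)cc1 | intermediate
8 | paeonol (2-hydroxy-4-methoxyacetophenone) | CC(=O)c1ccc(OC)cc1O | starting material
9 | 2-[4-(benzyloxy)phenyl]-8-{4-[(E)-3-(2-hydroxy-4-methoxyphenyl)-3-oxoprop-1-en-1-yl]phenoxy}-7-methoxy-4H-chromen-4-one | COc1ccc(C(=O)/C=C/c2ccc(Oc3c(OC)ccc4c(=O)cc(-c5ccc(OCc6ccccc6)cc5)oc34)cc2)c(O)c1 | intermediate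
10 | racemic 2-[4-(benzyloxy)phenyl]-7-methoxy-8-[4-(7-methoxy-4-oxochroman-2-yl)phenoxy]-4H-chromen-4-one (not isolated) | COc1ccc2c(c1)OC(c1ccc(Oc3c(OC)ccc4c(=O)cc(-c5ccc(OCc6ccccc6)cc5)oc34)cc1)CC2=O | intermediate
11 | 2-[4-(benzyloxy)phenyl]-7-methoxy-8-[4-(7-methoxy-4-oxo-4H-chromen-2-yl)phenoxy]-4H-chromen-4-one | COc1ccc2c(=O)cc(-c3ccc(Oc4c(OC)ccc5c(=O)cc(-c6ccc(OCc7ccccc7)cc6)oc45)cc3)oc2c1 | intermediate
12 | 2-(4-hydroxyphenyl)-7-methoxy-8-[4-(7-methoxy-4-oxo-4H-chromen-2-yl)phenoxy]-4H-chromen-4-one | COc1ccc2c(=O)cc(-c3ccc(Oc4c(OC)ccc5c(=O)cc(-c6ccc(O)cc6)oc45)cc3)oc2c1 | intermediate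
13 | 4-{7-methoxy-8-[4-(7-methoxy-4-oxo-4H-chromen-2-yl)phenoxy]-4-oxo-4H-chromen-2-yl}phenyl pivalate | COc1ccc2c(=O)cc(-c3ccc(Oc4c(OC)ccc5c(=O)cc(-c6ccc(OC(=O)C(C)(C)C)cc6)oc45)cc3)oc2c1 | intermediate
14 | 4-{7-methoxy-8-[4-(7-methoxy-4-oxo-5-(trifluoroacetoxy)-4H-chromen-2-yl)phenoxy]-4-oxo-5-(trifluoroacetoxy)-4H-chromen-2-yl}phenyl pivalate (not isolated) | COc1cc(OC(=O)C(F)(F)F)c2c(=O)cc(-c3ccc(Oc4c(OC)cc(OC(=O)C(F)(F)F)c5c(=O)cc(-c6ccc(OC(=O)C(C)(C)C)cc6)oc45)cc3)oc2c1 | intermediate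
15 | 4-{5-hydroxy-8-[4-(5-hydroxy-7-methoxy-4-oxo-4H-chromen-2-yl)phenoxy]-7-methoxy-4-oxo-4H-chromen-2-yl}phenyl pivalate | COc1cc(O)c2c(=O)cc(-c3ccc(Oc4c(OC)cc(O)c5c(=O)cc(-c6ccc(OC(=O)C(C)(C)C)cc6)oc45)cc3)oc2c1 | intermediate
16 | 5-hydroxy-8-[4-(5-hydroxy-7-methoxy-4-oxo-4H-chromen-2-yl)phenoxy]-2-(4-hydroxyphenyl)-7-methoxy-4H-chromen-4-one (CNP0415865.0) | COc1cc(O)c2c(=O)cc(-c3ccc(Oc4c(OC)cc(O)c5c(=O)cc(-c6ccc(O)cc6)oc45)cc3)oc2c1 | target

**Step count and risks**

Total step count: 9. Longest linear sequence: 9 steps (1 to 16); compounds 2, 6 and 8 are purchased.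

Steps most likely to fail:

1. Step 8. The trivalent iodine oxidant may degrade the electron-rich aryl ether rings by single-electron oxidation, the second unit may react incompletely, or the pivalate carbonyl may direct oxygenation ortho to the ester. The fallback brings both C5 oxygens in before the biflavone exists; it sets out from 2 and comes back at 16. Commercial 2,6-dihydroxy-4-methoxyacetophenone (CC(=O)c1c(O)cc(OC)cc1O) would be condensed with 2 (KOH, EtOH) to (E)-3-[4-(benzyloxy)phenyl]-1-(2,6-dihydroxy-4-methoxyphenyl)prop-2-en-1-one F1. I2/DMSO would close this symmetrical dihydroxychalcone to 2-[4-(benzyloxy)phenyl]-5-hydroxy-7-methoxy-4H-chromen-4-one F2. Elbs persulfate oxidation (K2S2O8, aq. KOH/pyridine) should attack para to the C5 phenoxide and give potassium 2-[4-(benzyloxy)phenyl]-5-hydroxy-7-methoxy-4-oxo-4H-chromen-8-yl sulfate F3, which hot dilute HCl would hydrolyse to 2-[4-(benzyloxy)phenyl]-5,8-dihydroxy-7-methoxy-4H-chromen-4-one F4; the oxygen enters after ring C is closed, so its place at C8 is unambiguous. The C8 hydroxyl (the C5 hydroxyl is chelated and unreactive) would be arylated with 6 (K2CO3, DMF, N2) to 4-({2-[4-(benzyloxy)phenyl]-5-hydroxy-7-methoxy-4-oxo-4H-chromen-8-yl}oxy)benzaldehyde F5. Claisen–Schmidt condensation with a second portion of 2,6-dihydroxy-4-methoxyacetophenone would give 2-[4-(benzyloxy)phenyl]-8-{4-[(E)-3-(2,6-dihydroxy-4-methoxyphenyl)-3-oxoprop-1-en-1-yl]phenoxy}-5-hydroxy-7-methoxy-4H-chromen-4-one F6, I2/DMSO would give 2-[4-(benzyloxy)phenyl]-5-hydroxy-8-[4-(5-hydroxy-7-methoxy-4-oxo-4H-chromen-2-yl)phenoxy]-7-methoxy-4H-chromen-4-one F7, and hydrogenolysis (H2, Pd/C) would give 16.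

2. Step 1. Enolisation of the doubly deprotonated acetophenone may be slow, and the catecholate may be oxidised by air over the long reaction. The fallback builds the flavone by acyl transfer, not by aldol condensation; it sets out from 1 and comes back at 5. Compound 1 would be acylated twice with 4-(benzyloxy)benzoyl chloride (O=C(Cl)c1ccc(OCc2ccccc2)cc1, pyridine) to 3-acetyl-6-methoxy-1,2-phenylene bis[4-(benzyloxy)benzoate] F8. Baker–Venkataraman rearrangement (KOtBu, THF) would move the aroyl group on the oxygen ortho to the acetyl group to the acetyl carbon and give 3-{3-[4-(benzyloxy)phenyl]-3-oxopropanoyl}-2-hydroxy-6-methoxyphenyl 4-(benzyloxy)benzoate F9. p-TsOH in toluene at reflux would cyclodehydrate this to 2-[4-(benzyloxy)phenyl]-7-methoxy-4-oxo-4H-chromen-8-yl 4-(benzyloxy)benzoate F10, and K2CO3 in MeOH would remove the remaining ester to give 5.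

3. Step 4. Hydroxide may attack C2 of the preformed flavone and open the ring with retro-Claisen cleavage, and the aldehyde is likely to be poorly soluble in the alcoholic medium. The fallback makes the enone by a Wittig olefination under neutral conditions; it sets out from 8 and comes back at 9. Paeonol 8 would be brominated at the methyl group with CuBr2 (EtOAc/CHCl3, reflux) to 2-bromo-1-(2-hydroxy-4-methoxyphenyl)ethan-1-one F11. PPh3 in toluene would give [2-(2-hydroxy-4-methoxyphenyl)-2-oxoethyl]triphenylphosphonium bromide F12, and aqueous Na2CO3 would give the stabilised ylide 1-(2-hydroxy-4-methoxyphenyl)-2-(triphenylphosphoranylidene)ethan-1-one F13. Heating F13 with 7 in toluene should give the E-chalcone 9.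

**Further compounds**

F1 | step 8 | (E)-3-[4-(benzyloxy)phenyl]-1-(2,6-dihydroxy-4-methoxyphenyl)prop-2-en-1-one | COc1cc(O)c(C(=O)/C=C/c2ccc(OCc3ccccc3)cc2)c(O)c1
F2 | step 8 | 2-[4-(benzyloxy)phenyl]-5-hydroxy-7-methoxy-4H-chromen-4-one | COc1cc(O)c2c(=O)cc(-c3ccc(OCc4ccccc4)cc3)oc2c1
F3 | step 8 | potassium 2-[4-(benzyloxy)phenyl]-5-hydroxy-7-methoxy-4-oxo-4H-chromen-8-yl sulfate | COc1cc(O)c2c(=O)cc(-c3ccc(OCc4ccccc4)cc3)oc2c1OS(=O)(=O)[O-].[K+]
F4 | step 8 | 2-[4-(benzyloxy)phenyl]-5,8-dihydroxy-7-methoxy-4H-chromen-4-one | COc1cc(O)c2c(=O)cc(-c3ccc(OCc4ccccc4)cc3)oc2c1O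
F5 | step 8 | 4-({2-[4-(benzyloxy)phenyl]-5-hydroxy-7-methoxy-4-oxo-4H-chromen-8-yl}oxy)benzaldehyde | COc1cc(O)c2c(=O)cc(-c3ccc(OCc4ccccc4)cc3)oc2c1Oc1ccc(C=O)cc1
F6 | step 8 | 2-[4-(benzyloxy)phenyl]-8-{4-[(E)-3-(2,6-dihydroxy-4-methoxyphenyl)-3-oxoprop-1-en-1-yl]phenoxy}-5-hydroxy-7-methoxy-4H-chromen-4-one | COc1cc(O)c(C(=O)/C=C/c2ccc(Oc3c(OC)cc(O)c4c(=O)cc(-c5ccc(OCc6ccccc6)cc5)oc34)cc2)c(O)c1
F7 | step 8 | 2-[4-(benzyloxy)phenyl]-5-hydroxy-8-[4-(5-hydroxy-7-methoxy-4-oxo-4H-chromen-2-yl)phenoxy]-7-methoxy-4H-chromen-4-one | COc1cc(O)c2c(=O)cc(-c3ccc(Oc4c(OC)cc(O)c5c(=O)cc(-c6ccc(OCc7ccccc7)cc6)oc45)cc3)oc2c1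
F8 | step 1 | 3-acetyl-6-methoxy-1,2-phenylene bis[4-(benzyloxy)benzoate] | CC(=O)c1ccc(OC)c(OC(=O)c2ccc(OCc3ccccc3)cc2)c1OC(=O)c1ccc(OCc2ccccc2)cc1
F9 | step 1 | 3-{3-[4-(benzyloxy)phenyl]-3-oxopropanoyl}-2-hydroxy-6-methoxyphenyl 4-(benzyloxy)benzoate | COc1ccc(C(=O)CC(=O)c2ccc(OCc3ccccc3)cc2)c(O)c1OC(=O)c1ccc(OCc2ccccc2)cc1
F10 | step 1 | 2-[4-(benzyloxy)phenyl]-7-methoxy-4-oxo-4H-chromen-8-yl 4-(benzyloxy)benzoate | COc1ccc2c(=O)cc(-c3ccc(OCc4ccccc4)cc3)oc2c1OC(=O)c1ccc(OCc2ccccc2)cc1
F11 | step 4 | 2-bromo-1-(2-hydroxy-4-methoxyphenyl)ethan-1-one | COc1ccc(C(=O)CBr)c(O)c1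
F12 | step 4 | [2-(2-hydroxy-4-methoxyphenyl)-2-oxoethyl]triphenylphosphonium bromide | COc1ccc(C(=O)C[P+](c2ccccc2)(c2ccccc2)c2ccccc2)c(O)c1.[Br-]
F13 | step 4 | 1-(2-hydroxy-4-methoxyphenyl)-2-(triphenylphosphoranylidene)ethan-1-one | COc1ccc(C(=O)C=P(c2ccccc2)(c2ccccc2)c2ccccc2)c(O)c1
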